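**Retrosynthetic overview**
Ring C (the 14-membered ring) is cut at C7'–C8' (ring-closing B-alkyl Suzuki–Miyaura coupling on a Z alkenyl iodide, made last) and at C5–C1' (aryl Grignard plus allylic chloride); C1'–C7' comes from nerol, which brings the Z C2'=C3' bond, and the Z C6'=C7' bond is set by an iodo-Wittig reaction.
O6–C11' and C10' come from O6-alkylation with 2-bromo-2-methylpropanal and a catalytic enantioselective vinyl transfer (C10' S); C3 (R) is bought as (R)-1-bromopropan-2-ol.
Ring B (lactone: C1, O2, C3, C4, C4a, C8a) is closed by forming C4–C4a in a palladium/norbornene relay (Catellani reaction) on the (R)-1-bromopropan-2-yl ester of a 5-iodo-2,4-dioxygenated benzoic acid; C5 leaves the step as a boronate and is turned back into the iodide that later takes the chain.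
Feature that makes this possible: in ring A, C4a is meta to both ring oxygens (no electrophilic access), but it is the only C–H ortho to C5, the carbon that iodination selects (para to O8, ortho to O6), and its other neighbour C8a carries the carboxyl whose ester oxygen O2 holds C3–C4; palladium entering at C5 is passed to C4a through a temporary norbornene-bridged palladacycle (a ring not in the target, cleaved in the same operation) and meets C4 in a six-membered closure.
Order of ring formation: ring A is bought, ring B in step 5, ring C in step 15.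

Key step: step 5

Remark: locants are those of isochroman-1-one for rings A and B (C1, O2, C3, C4, C4a, C5–C8, C8a) and C1'–C11' for the chain of ring C (C1' on C5, C11' on O6); both ring double bonds of the given SMILES are Z and are built as Z; (R)-1-bromopropan-2-ol is taken as a catalogue compound (otherwise one step from (R)-propylene oxide and HBr).

**Route**

Step 1
Reactants: 1 methyl 2,4-dihydroxybenzoate
Product: 2 methyl 2,4-dihydroxy-5-iodobenzoate
Conditions: NIS (1.0 equiv), TsOH (cat.), MeCN, 0 °C to rt
Reagents that add atoms: N-iodosuccinimide, O=C1CCC(=O)N1I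
Why: Electrophilic aromatic iodination should go to C5 of the benzoate (para to the 2-OH, ortho to the 4-OH, unhindered), the future C5 of ring A, because the position between the two hydroxyls is the more crowded one.

Step 2
Reactants: 2 methyl 2,4-dihydroxy-5-iodobenzoate
Product: 3 methyl 5-iodo-2,4-bis(methoxymethoxy)benzoate
Conditions: NaH (2.4 equiv), MOMCl (2.4 equiv), DMF, 0 °C to rt
Reagents that add atoms: chloromethyl methyl ether, COCCl
Why: Williamson-type O-alkylation of both phenoxides; the MOM groups keep the 2-oxygen from attacking the bromide tether later and give C6 of ring A the ortho substituent that the palladium/norbornene relay needs.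

Step 3
Reactants: 3 methyl 5-iodo-2,4-bis(methoxymethoxy)benzoate
Product: 4 5-iodo-2,4-bis(methoxymethoxy)benzoic acid
Conditions: LiOH, THF/MeOH/H2O, 50 °C; cold 1 M HCl to pH 4
Reagents that add atoms: lithium hydroxide, [Li+].[OH-]
Why: Saponification of the methyl ester (acyl substitution by hydroxide); MOM aryl ethers and the aryl iodide are inert to aqueous base and to the brief cold acidification.

Step 4
Reactants: 4 5-iodo-2,4-bis(methoxymethoxy)benzoic acid; 5 (R)-1-bromopropan-2-ol
Product: 6 (2R)-1-bromopropan-2-yl 5-iodo-2,4-bis(methoxymethoxy)benzoate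
Conditions: EDC·HCl, DMAP (cat.), CH2Cl2, 0 °C to rt
Reagents that add atoms: none
Why: Steglich esterification forms only the acyl C–O bond, so the carbinol carbon of 5 keeps its R configuration and becomes C3 of the target.

Step 5
Reactants: 6 (2R)-1-bromopropan-2-yl 5-iodo-2,4-bis(methoxymethoxy)benzoate
Product: 7 (3R)-6,8-bis(methoxymethoxy)-3-methyl-5-(4,4,5,5-tetramethyl-1,3,2-dioxaborolan-2-yl)isochroman-1-one
Conditions: Pd(OAc)2 (10 mol %), P(2-furyl)3 (25 mol %), norbornene (2 equiv), B2pin2 (1.5 equiv), Cs2CO3 (3 equiv), MeCN (0.02 M), 85 °C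
Reagents that add atoms: bis(pinacolato)diboron, CC1(C)OB(OC1(C)C)B1OC(C)(C)C(C)(C)O1
Why: Proposed new method: Zerovalent palladium inserts into C5–I, norbornene carbopalladation and cyclometalation at C4a–H (the only C–H ortho to C5) give the divalent aryl–norbornyl palladacycle, and the CH2Br carbon C4, held by the C8a ester, adds oxidatively to it (tetravalent palladium) and is coupled to C4a by reductive elimination. With both positions ortho to C5 now substituted, norbornene is expelled by β-carbon elimination and the C5–Pd bond is borylated by B2pin2 (Miyaura-type termination). The closest known reaction type is the Catellani reaction in its ring-forming version, in which a bromoalkyl chain tethered meta to the iodide alkylates the ortho position in between, together with ipso-borylation as a known termination; new are the ester tether and the β-acyloxy bromide. Ring B closes in a 6-exo-tet sense at C4 through a seven-membered palladacycle that requires the s-cis ester rotamer, which the long-lived palladacycle can wait for. No stereocentre is formed, and C3 keeps the R configuration brought in by 5 because bonding occurs at the neighbouring CH2. The step needs alkylation at C4a before termination at C5 and substitution instead of loss of HBr: the first is secured by the ortho OMOM group (fast norbornene insertion, slow direct borylation) and the intramolecular electrophile, the second by the carbonate base and the primary bromide.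

Step 6
Reactants: 7 (3R)-6,8-bis(methoxymethoxy)-3-methyl-5-(4,4,5,5-tetramethyl-1,3,2-dioxaborolan-2-yl)isochroman-1-one
Product: 8 (3R)-5-iodo-6,8-bis(methoxymethoxy)-3-methylisochroman-1-one
Conditions: NaI, TsNClNa (chloramine-T), THF/H2O, 0 °C to rt
Reagents that add atoms: sodium iodide, [Na+].[I-]
Why: Ipso-iododeboronation (halodeboronation) by electrophilic iodine should replace boron at C5 faster than it attacks the hindered C7–H, and returns the C5 handle as an iodide without touching the MOM ethers or the lactone.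

Step 7
Reactants: 8 (3R)-5-iodo-6,8-bis(methoxymethoxy)-3-methylisochroman-1-one
Product: 9 (3R)-6,8-dihydroxy-5-iodo-3-methylisochroman-1-one
Conditions: TFA/CH2Cl2/H2O (10:40:1), 0 °C to rt
Reagents that add atoms: none
Why: Acid-catalysed acetal hydrolysis removes both MOM groups, and the lactone and the aryl iodide should survive the short cold exposure to TFA.

Step 8
Reactants: 9 (3R)-6,8-dihydroxy-5-iodo-3-methylisochroman-1-one; 10 2-bromo-2-methylpropanal
Product: 11 2-{[(3R)-8-hydroxy-5-iodo-3-methyl-1-oxoisochroman-6-yl]oxy}-2-methylpropanal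
Conditions: K2CO3 (1.1 equiv), DMF, 0 °C to rt
Reagents that add atoms: none
Why: Williamson ether synthesis on an activated tertiary α-bromo aldehyde that cannot enolise: the 6-OH (para to the lactone carbonyl, ortho to iodine) is far more acidic and nucleophilic than the 8-OH that is hydrogen-bonded to C1=O, so only O6 is alkylated and the O6–C11' bond of ring C is made.

Step 9
Reactants: 11 2-{[(3R)-8-hydroxy-5-iodo-3-methyl-1-oxoisochroman-6-yl]oxy}-2-methylpropanal
Product: 12 (3R)-8-hydroxy-6-{[(3S)-3-hydroxy-2-methylpent-4-en-2-yl]oxy}-5-iodo-3-methylisochroman-1-one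
Conditions: (CH2=CH)2Zn (3 equiv, from CH2=CHMgBr and ZnCl2, magnesium salts precipitated with 1,4-dioxane), (−)-MIB (10 mol %), toluene, −20 °C; aq NH4Cl
Reagents that add atoms: vinylmagnesium bromide, C=C[Mg]Br
Why: Catalytic enantioselective organozinc addition to an aldehyde: the zinc aminoalkoxide of (−)-MIB should transfer vinyl to the Si face of the α-quaternary aldehyde (the sense of its dialkylzinc additions) and set C10' as S, the lactone and aryl iodide are inert to organozincs, and the minor C10' epimer is a diastereomer that chromatography can remove.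

Step 10
Reactants: 12 (3R)-8-hydroxy-6-{[(3S)-3-hydroxy-2-methylpent-4-en-2-yl]oxy}-5-iodo-3-methylisochroman-1-one
Product: 14 (3R)-6-{[(3S)-3-(tert-butyldimethylsilyloxy)-2-methylpent-4-en-2-yl]oxy}-8-hydroxy-5-iodo-3-methylisochroman-1-one, via bis-silyl ether 13 (not isolated)
Conditions: TBSOTf (2.5 equiv), 2,6-lutidine, CH2Cl2, 0 °C; then K2CO3, MeOH, 0 °C
Reagents that add atoms: tert-butyldimethylsilyl trifluoromethanesulfonate, CC(C)(C)[Si](C)(C)OS(=O)(=O)C(F)(F)F
Why: Silyl triflate silylation protects the hindered C10' alcohol (and for a short time the phenol), and methanolysis then cleaves only the labile aryl silyl ether next to the lactone carbonyl, which frees the 8-OH that shields the lactone as its magnesium phenoxide in step 14.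

Step 11
Reactants: 15 nerol ((2Z)-3,7-dimethylocta-2,6-dien-1-ol)
Product: 16 neryl chloride ((2Z)-1-chloro-3,7-dimethylocta-2,6-diene)
Conditions: NCS, Me2S, CH2Cl2, −40 to 0 °C
Reagents that add atoms: N-chlorosuccinimide, O=C1CCC(=O)N1Cl
Why: Corey–Kim chlorination (SN2 displacement of the alkoxysulfonium group by chloride) converts the primary allylic alcohol without allylic transposition or loss of the Z geometry.

Step 12
Reactants: 16 neryl chloride ((2Z)-1-chloro-3,7-dimethylocta-2,6-diene)
Product: 17 (4Z)-6-chloro-4-methylhex-4-enal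
Conditions: O3 (1.0 equiv), pyridine, CH2Cl2, −78 °C; then Me2S
Reagents that add atoms: ozone, [O-][O+]=O
Why: Ozonolysis with one equivalent of ozone should cleave the electron-rich terminal isopropylidene double bond and spare the 2,3-double bond, which is deactivated by the allylic chlorine.

Step 13
Reactants: 17 (4Z)-6-chloro-4-methylhex-4-enal
Product: 18 (2Z,6Z)-1-chloro-7-iodo-3-methylocta-2,6-diene
Conditions: EtPPh3I, n-BuLi, THF, rt; I2, −78 °C; NaN(SiMe3)2, −20 °C; then 17, −78 °C
Reagents that add atoms: ethyltriphenylphosphonium iodide, CC[P+](c1ccccc1)(c1ccccc1)c1ccccc1.[I-]; iodine, II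
Why: Stork–Zhao-type Wittig olefination with the α-iodo ylide gives the 2-iodoalk-2-ene with iodine cis to the chain (Z) through kinetic oxaphosphetane formation at low temperature, which fixes the geometry of the future C6'=C7' bond.

Step 14
Reactants: 14 (3R)-6-{[(3S)-3-(tert-butyldimethylsilyloxy)-2-methylpent-4-en-2-yl]oxy}-8-hydroxy-5-iodo-3-methylisochroman-1-one; 18 (2Z,6Z)-1-chloro-7-iodo-3-methylocta-2,6-diene
Product: 20 (3R)-6-{[(3S)-3-(tert-butyldimethylsilyloxy)-2-methylpent-4-en-2-yl]oxy}-8-hydroxy-5-[(2Z,6Z)-7-iodo-3-methylocta-2,6-dien-1-yl]-3-methylisochroman-1-one, via arylmagnesium chloride 19 (not isolated)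
Conditions: MeMgCl (1.0 equiv), THF, −30 °C; i-PrMgCl·LiCl (1.2 equiv), −15 °C; then Li2CuCl4 (5 mol %), 18, −30 to 0 °C; aq NH4Cl
Reagents that add atoms: none
Why: Iodine–magnesium exchange (after deprotonation of the phenol, whose magnesium phenoxide deactivates the lactone carbonyl) gives the C5 arylmagnesium, and the Li2CuCl4-catalysed coupling with the primary allylic chloride should take the SN2 (α) course with retention of both Z double bonds, while the alkenyl iodide does not react with organocopper species at this temperature.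

Step 15
Reactants: 20 (3R)-6-{[(3S)-3-(tert-butyldimethylsilyloxy)-2-methylpent-4-en-2-yl]oxy}-8-hydroxy-5-[(2Z,6Z)-7-iodo-3-methylocta-2,6-dien-1-yl]-3-methylisochroman-1-one
Product: 22 10'-O-(tert-butyldimethylsilyl)chrysomutanin, via B-alkylborane 21 (not isolated)
Conditions: 9-BBN (3 equiv), THF, rt; then slow addition to Pd(dppf)Cl2 (20 mol %), AsPh3, Cs2CO3, DMF/THF/H2O, 50 °C (final 1 mM)
Reagents that add atoms: none
Why: 9-BBN hydroborates only the monosubstituted alkene (anti-Markovnikov), and the intramolecular B-alkyl Suzuki–Miyaura coupling with the alkenyl iodide under high dilution closes the 14-membered ring C at C7'–C8' with retention of the Z geometry; no stereocentre is formed.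

Step 16
Reactants: 22 10'-O-(tert-butyldimethylsilyl)chrysomutanin
Product: 23 chrysomutanin
Conditions: HF·pyridine, pyridine, THF, 0 °C to rt
Reagents that add atoms: none
Why: Fluoride-induced desilylation of the secondary TBS ether under buffered conditions should leave the aryl tert-alkyl ether, the lactone and the trisubstituted Z alkenes untouched.

**Compound list**
1 | methyl 2,4-dihydroxybenzoate | COC(=O)c1ccc(O)cc1O | starting material
2 | methyl 2,4-dihydroxy-5-iodobenzoate | COC(=O)c1cc(I)c(O)cc1O | intermediate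
3 | methyl 5-iodo-2,4-bis(methoxymethoxy)benzoate | COCOc1cc(OCOC)c(C(=O)OC)cc1I | intermediate
4 | 5-iodo-2,4-bis(methoxymethoxy)benzoic acid | COCOc1cc(OCOC)c(C(=O)O)cc1I | intermediate
5 | (R)-1-bromopropan-2-ol | C[C@@H](O)CBr | starting material
6 | (2R)-1-bromopropan-2-yl 5-iodo-2,4-bis(methoxymethoxy)benzoate | C[C@@H](OC(=O)c1cc(I)c(OCOC)cc1OCOC)CBr | intermediate
7 | (3R)-6,8-bis(methoxymethoxy)-3-methyl-5-(4,4,5,5-tetramethyl-1,3,2-dioxaborolan-2-yl)isochroman-1-one | C[C@@H]1Cc2c(B3OC(C)(C)C(C)(C)O3)c(OCOC)cc(OCOC)c2C(=O)O1 | intermediate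
8 | (3R)-5-iodo-6,8-bis(methoxymethoxy)-3-methylisochroman-1-one | C[C@@H]1Cc2c(I)c(OCOC)cc(OCOC)c2C(=O)O1 | intermediate
9 | (3R)-6,8-dihydroxy-5-iodo-3-methylisochroman-1-one | C[C@@H]1Cc2c(I)c(O)cc(O)c2C(=O)O1 | intermediate
10 | 2-bromo-2-methylpropanal | CC(C)(Br)C=O | starting material
11 | 2-{[(3R)-8-hydroxy-5-iodo-3-methyl-1-oxoisochroman-6-yl]oxy}-2-methylpropanal | C[C@@H]1Cc2c(I)c(OC(C)(C)C=O)cc(O)c2C(=O)O1 | intermediate
12 | (3R)-8-hydroxy-6-{[(3S)-3-hydroxy-2-methylpent-4-en-2-yl]oxy}-5-iodo-3-methylisochroman-1-one | C[C@@H]1Cc2c(I)c(OC(C)(C)[C@@H](O)C=C)cc(O)c2C(=O)O1 | intermediate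
13 | (3R)-8-(tert-butyldimethylsilyloxy)-6-{[(3S)-3-(tert-butyldimethylsilyloxy)-2-methylpent-4-en-2-yl]oxy}-5-iodo-3-methylisochroman-1-one (bis-silyl ether) | C[C@@H]1Cc2c(I)c(OC(C)(C)[C@@H](O[Si](C)(C)C(C)(C)C)C=C)cc(O[Si](C)(C)C(C)(C)C)c2C(=O)O1 | intermediate
14 | (3R)-6-{[(3S)-3-(tert-butyldimethylsilyloxy)-2-methylpent-4-en-2-yl]oxy}-8-hydroxy-5-iodo-3-methylisochroman-1-one | C[C@@H]1Cc2c(I)c(OC(C)(C)[C@@H](O[Si](C)(C)C(C)(C)C)C=C)cc(O)c2C(=O)O1 | intermediate
15 | nerol ((2Z)-3,7-dimethylocta-2,6-dien-1-ol) | CC(C)=CCC/C(C)=C\CO | starting material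
16 | neryl chloride ((2Z)-1-chloro-3,7-dimethylocta-2,6-diene) | CC(C)=CCC/C(C)=C\CCl | intermediate
17 | (4Z)-6-chloro-4-methylhex-4-enal | O=CCC/C(C)=C\CCl | intermediate
18 | (2Z,6Z)-1-chloro-7-iodo-3-methylocta-2,6-diene | ClC/C=C(C)\CC/C=C(C)\I | intermediate
19 | arylmagnesium chloride of 14 (C5–MgCl, 8-O–MgCl) | C[C@@H]1Cc2c([Mg]Cl)c(OC(C)(C)[C@@H](O[Si](C)(C)C(C)(C)C)C=C)cc(O[Mg]Cl)c2C(=O)O1 | intermediate
20 | (3R)-6-{[(3S)-3-(tert-butyldimethylsilyloxy)-2-methylpent-4-en-2-yl]oxy}-8-hydroxy-5-[(2Z,6Z)-7-iodo-3-methylocta-2,6-dien-1-yl]-3-methylisochroman-1-one | C[C@@H]1Cc2c(C/C=C(C)\CC/C=C(C)\I)c(OC(C)(C)[C@@H](O[Si](C)(C)C(C)(C)C)C=C)cc(O)c2C(=O)O1 | intermediate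
21 | B-alkylborane of 20 (C8'–B and 8-O–B, both 9-borabicyclo[3.3.1]nonan-9-yl) | C[C@@H]1Cc2c(C/C=C(C)\CC/C=C(C)\I)c(OC(C)(C)[C@@H](O[Si](C)(C)C(C)(C)C)CCB3C4CCCC3CCC4)cc(OB3C4CCCC3CCC4)c2C(=O)O1 | intermediate
22 | 10'-O-(tert-butyldimethylsilyl)chrysomutanin | C/C1=C/Cc2c(cc(O)c3c2C[C@@H](C)OC3=O)OC(C)(C)[C@@H](O[Si](C)(C)C(C)(C)C)CC/C(C)=C\CC1 | intermediate
23 | chrysomutanin | C/C1=C/Cc2c(cc(O)c3c2C[C@@H](C)OC3=O)OC(C)(C)[C@@H](O)CC/C(C)=C\CC1 | target

**Step count and risks**
Total step count: 16. Longest linear sequence: 13 steps (steps 1–10 and 14–16, from compound 1); the chain branch (steps 11–13) joins at step 14.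

Steps most likely to fail:

Step 5 (bears the label). What may go wrong: termination at C5 by borylation before palladium has been relayed to C4a, or base-induced loss of HBr from the tether to an enol ester. Fallback with known chemistry, setting out from acid 4 and coming back at 8: the Pd(OAc)2-catalysed, carboxylate-directed ortho-C–H alkylation of benzoic acids with terminal epoxides, which lactonises in the same pot (4, (R)-propylene oxide, Pd(OAc)2, N-acetylvaline, KOAc, (CF3)2CHOH, 75 °C). C4a is the only position ortho to the carboxylate, the aryl–palladium attacks the CH2 terminus of the epoxide so that C3 stays R, and the C5 iodide should persist because no zerovalent palladium is formed. No compound outside the compound list is made (entry F0).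

Step 15. What may go wrong: intermolecular coupling to oligomers instead of ring closure, and protodeboronation of the hindered γ-silyloxy alkylborane before transmetalation. Fallback, setting out from 20 and coming back at 22: the organoboron/base manifold is replaced by a nickel-catalysed reductive coupling of two carbon–iodine bonds. Hydroboration–oxidation of 20 (9-BBN, then NaBO3) gives (3R)-6-{[(3S)-3-(tert-butyldimethylsilyloxy)-5-hydroxy-2-methylpentan-2-yl]oxy}-8-hydroxy-5-[(2Z,6Z)-7-iodo-3-methylocta-2,6-dien-1-yl]-3-methylisochroman-1-one F1. Appel iodination (I2, PPh3, imidazole) gives the primary iodide (3R)-6-{[(3S)-3-(tert-butyldimethylsilyloxy)-5-iodo-2-methylpentan-2-yl]oxy}-8-hydroxy-5-[(2Z,6Z)-7-iodo-3-methylocta-2,6-dien-1-yl]-3-methylisochroman-1-one F2. Slow addition of F2 to NiBr2(dme), 4,4'-di-tert-butyl-2,2'-bipyridine and Mn in DMA (alkenyl–alkyl cross-electrophile coupling, geometry-retentive) should close ring C to 22.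

Step 9. What may go wrong: poor facial selectivity, because the zinc phenoxide formed from the free 8-OH can open an uncatalysed addition pathway. Fallback, setting out from 11 and coming back at 12: stereocontrol is moved from a catalytic C–C bond formation to a reagent-controlled reduction. CH2=CHMgBr (THF, −78 °C) adds to the aldehyde to give both C3' epimers of (3R)-8-hydroxy-6-[(3-hydroxy-2-methylpent-4-en-2-yl)oxy]-5-iodo-3-methylisochroman-1-one F3. MnO2 oxidation gives the vinyl ketone (3R)-8-hydroxy-5-iodo-3-methyl-6-[(2-methyl-3-oxopent-4-en-2-yl)oxy]isochroman-1-one F4. Corey–Bakshi–Shibata reduction with (R)-Me-CBS and BH3·SMe2 (quaternary C11' as the large group, vinyl as the small one) should give 12.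

Further compounds
F0 | step 5 | none | none
F1 | step 15 | (3R)-6-{[(3S)-3-(tert-butyldimethylsilyloxy)-5-hydroxy-2-methylpentan-2-yl]oxy}-8-hydroxy-5-[(2Z,6Z)-7-iodo-3-methylocta-2,6-dien-1-yl]-3-methylisochroman-1-one | C[C@@H]1Cc2c(C/C=C(C)\CC/C=C(C)\I)c(OC(C)(C)[C@@H](O[Si](C)(C)C(C)(C)C)CCO)cc(O)c2C(=O)O1
F2 | step 15 | (3R)-6-{[(3S)-3-(tert-butyldimethylsilyloxy)-5-iodo-2-methylpentan-2-yl]oxy}-8-hydroxy-5-[(2Z,6Z)-7-iodo-3-methylocta-2,6-dien-1-yl]-3-methylisochroman-1-one | C[C@@H]1Cc2c(C/C=C(C)\CC/C=C(C)\I)c(OC(C)(C)[C@@H](O[Si](C)(C)C(C)(C)C)CCI)cc(O)c2C(=O)O1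
F3 | step 9 | (3R)-8-hydroxy-6-[(3-hydroxy-2-methylpent-4-en-2-yl)oxy]-5-iodo-3-methylisochroman-1-one (both C3' epimers) | C[C@@H]1Cc2c(I)c(OC(C)(C)C(O)C=C)cc(O)c2C(=O)O1
F4 | step 9 | (3R)-8-hydroxy-5-iodo-3-methyl-6-[(2-methyl-3-oxopent-4-en-2-yl)oxy]isochroman-1-one | C[C@@H]1Cc2c(I)c(OC(C)(C)C(=O)C=C)cc(O)c2C(=O)O1
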